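The butenolide ring (O1–C2–C3–C4–C5) is cut at two bonds, C4–aryl (ring A) and O1–C2. In this ring the C3=C4 alkene carries the aryl group on C4 and the hydrogen on C3 on the same side, so C2 and C5 are cis. That pattern is what a syn addition of Ar–H to a C3≡C4 triple bond leaves behind. One rhodium-catalysed operation joins an arylboronate to a racemic 4-hydroxy-2-ynoate that already bears the C6 benzyl group (ring B), and the cis hydroxy ester closes to the lactone in the same flask. All four bromines are present from the start. The C5=C6 alkene and the free phenols come last.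

Key step: step 6

Remark on the chemistry: lactone numbering is used throughout (O1, C2 = carbonyl, C3, C4, C5, exocyclic C6; ring A on C4, ring B on C6). Compounds 9–11 and 13 are racemic. This is immaterial, because C5 becomes sp2 and the Z C5=C6 alkene is the only stereo-element of the target. Compounds 1, 3 and 7 are assumed to be purchased.

**Step 1**
Reactants: 1 2,6-dibromoanisole
Product: 2 2-(3,5-dibromo-4-methoxyphenyl)-4,4,5,5-tetramethyl-1,3,2-dioxaborolane
Conditions: B2pin2 (1.0 equiv), [Ir(OMe)(cod)]2 (1.5 mol %), 4,4'-di-tert-butyl-2,2'-bipyridine (3 mol %), cyclohexane, 80 °C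
Reagents that add atoms: bis(pinacolato)diboron, CC1(C)OB(OC1(C)C)B1OC(C)(C)C(C)(C)O1
Why: Hartwig–Miyaura aromatic C–H borylation is governed by sterics, so boron should enter only at C4 of 1, the single C–H bond with no ortho substituent, while the iridium boryl catalyst leaves the C–Br bonds alone.

**Step 2**
Reactants: 3 3,5-dibromo-4-hydroxybenzaldehyde
Product: 4 3,5-dibromo-4-methoxybenzaldehyde
Conditions: MeI (1.5 equiv), K2CO3 (2 equiv), DMF, rt
Reagents that add atoms: iodomethane, CI
Why: Williamson ether synthesis, in which K2CO3 fully ionises the acidic 2,6-dibromophenol and the small electrophile MeI reaches the flanked phenoxide oxygen, the aldehyde having no enolisable position.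

**Step 3**
Reactants: 4 3,5-dibromo-4-methoxybenzaldehyde
Product: 5 1,3-dibromo-2-methoxy-5-(2-methoxyethenyl)benzene (E/Z mixture)
Conditions: Ph3P(CH2OMe)Cl (1.3 equiv), KOtBu (1.3 equiv), THF, 0 °C to rt
Reagents that add atoms: (methoxymethyl)triphenylphosphonium chloride, [Cl-].COC[P+](c1ccccc1)(c1ccccc1)c1ccccc1
Why: Wittig methoxymethylenation of a non-enolisable aromatic aldehyde is reliable, and the alkene geometry does not matter because both isomers hydrolyse to the same aldehyde.

**Step 4**
Reactants: 5 1,3-dibromo-2-methoxy-5-(2-methoxyethenyl)benzene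
Product: 6 2-(3,5-dibromo-4-methoxyphenyl)acetaldehyde
Conditions: 2 M aq HCl, THF, 50 °C; used at once
Reagents that add atoms: water, O
Why: Acid-catalysed enol ether hydrolysis (protonation at the benzylic carbon, hydration of the oxocarbenium ion, loss of methanol) completes the one-carbon homologation without touching aryl bromides or aryl methyl ethers, and immediate use of 6 forestalls self-aldol reaction.

**Step 5**
Reactants: 6 2-(3,5-dibromo-4-methoxyphenyl)acetaldehyde; 7 methyl propiolate
Product: 9 methyl 5-(3,5-dibromo-4-methoxyphenyl)-4-hydroxypent-2-ynoate (racemic), via methyl 3-lithiopropiolate 8 (not isolated)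
Conditions: 7 (1.3 equiv), LiN(SiMe3)2 (1.25 equiv), THF, −78 °C; then 6, −78 °C; AcOH quench at −78 °C
Reagents that add atoms: none
Why: In this 1,2-addition of a lithium acetylide to an aldehyde the ester-stabilised acetylide 8 is a weak base, so carbonyl addition should outrun enolisation of 6 at −78 °C, no free amide or alkyllithium remains to disturb the C–Br bonds, and the new C5 carbinol centre forms racemic, which is harmless because step 7 erases it.

**Step 6**
Reactants: 9 methyl 5-(3,5-dibromo-4-methoxyphenyl)-4-hydroxypent-2-ynoate; 2 2-(3,5-dibromo-4-methoxyphenyl)-4,4,5,5-tetramethyl-1,3,2-dioxaborolane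
Product: 11 5-(3,5-dibromo-4-methoxybenzyl)-4-(3,5-dibromo-4-methoxyphenyl)furan-2(5H)-one (racemic), via Z-hydroxy enoate 10 (not isolated)
Conditions: 2 (1.5 equiv), [Rh(OH)(cod)]2 (3 mol %), 1,4-dioxane/H2O (10:1), 60 °C, no added base
Reagents that add atoms: none
Why: The hydroxo complex of monovalent rhodium takes the aryl group from 2 without external base, the aryl–rhodium bond adds syn across the C3≡C4 triple bond of 9, and water cleaves the alkenyl–rhodium bond with retention, which regenerates the hydroxo complex and gives enoate 10. The closest known reaction type is the rhodium-catalysed hydroarylation of 4-hydroxy-2-alkynoates by arylboron reagents with follow-up lactonisation, so only the substitution pattern is new. In 10 the C5 hydroxyl and the ester lie on the same side of the alkene, so O1 attacks C2 in a 5-exo-trig acyl substitution, methanol leaves and the butenolide ring closes. No stereocentre is created, since C5 arrives racemic from 9, and the concerted migratory insertion fixes the alkene geometry. The step needs aryl delivery to C4 and not C3, which the ester secures by polarising the alkyne so that rhodium ends on the α-carbon C3, and it needs four intact C–Br bonds, which is expected because phosphine-free aryl complexes of monovalent rhodium do not insert into aryl bromides at this temperature. A 1,4-shift of rhodium from C3 to an ortho carbon of ring A would be harmless because protonolysis leads to the same product, the excess of 2 covers protodeboronation, and the absence of base protects 9 from isomerisation to the 4-oxo enoate.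

**Step 7**
Reactants: 11 5-(3,5-dibromo-4-methoxybenzyl)-4-(3,5-dibromo-4-methoxyphenyl)furan-2(5H)-one
Product: 12 tert-butyl{[5-(3,5-dibromo-4-methoxybenzyl)-4-(3,5-dibromo-4-methoxyphenyl)furan-2-yl]oxy}dimethylsilane
Conditions: TBSOTf (1.2 equiv), Et3N (2 equiv), CH2Cl2, 0 °C; short work-up, used crude
Reagents that add atoms: tert-butyldimethylsilyl trifluoromethanesulfonate, CC(C)(C)[Si](C)(C)OS(=O)(=O)C(F)(F)F
Why: Soft enolisation of a butenolide (silyl triflate activation of the C2 carbonyl, removal of the acidic C5–H by the amine) is the standard silyl dienol ether formation that gives the aromatic 2-silyloxyfuran and erases the C5 stereocentre.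

**Step 8**
Reactants: 12 tert-butyl{[5-(3,5-dibromo-4-methoxybenzyl)-4-(3,5-dibromo-4-methoxyphenyl)furan-2-yl]oxy}dimethylsilane
Product: 14 (Z)-5-(3,5-dibromo-4-methoxybenzylidene)-4-(3,5-dibromo-4-methoxyphenyl)furan-2(5H)-one, via C5-bromolactone 13 (not isolated)
Conditions: NBS (1.05 equiv), CH2Cl2, −78 °C, dark; then DBU (2 equiv), −78 °C to rt
Reagents that add atoms: none
Why: Electrophilic bromination of a 2-silyloxyfuran at its nucleophilic C5 terminus is followed by base-induced dehydrobromination, for which C6–H is the only β-hydrogen; the Z alkene should result because the E isomer would press ring B against ring A on C4, and the aryl rings resist NBS because both positions ortho to each methoxy group are already brominated.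

**Step 9**
Reactants: 14 (Z)-5-(3,5-dibromo-4-methoxybenzylidene)-4-(3,5-dibromo-4-methoxyphenyl)furan-2(5H)-one
Product: 15 rubrolide A, (Z)-5-(3,5-dibromo-4-hydroxybenzylidene)-4-(3,5-dibromo-4-hydroxyphenyl)furan-2(5H)-one
Conditions: BBr3 (5 equiv), CH2Cl2, −78 °C to rt; then H2O
Reagents that add atoms: none
Why: BBr3 cleavage of aryl methyl ethers (coordination of boron to oxygen, SN2 attack of bromide on methyl, hydrolysis of the aryl borates on work-up) is a standard deprotection that enol lactones of this type tolerate, and the Z alkene, being the more stable isomer, has no incentive to isomerise.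

**Compound list**
1 | 2,6-dibromoanisole | COc1c(Br)cccc1Br | starting material
2 | 2-(3,5-dibromo-4-methoxyphenyl)-4,4,5,5-tetramethyl-1,3,2-dioxaborolane | COc1c(Br)cc(cc1Br)B1OC(C)(C)C(C)(C)O1 | intermediate
3 | 3,5-dibromo-4-hydroxybenzaldehyde | O=Cc1cc(Br)c(O)c(Br)c1 | starting material
4 | 3,5-dibromo-4-methoxybenzaldehyde | O=Cc1cc(Br)c(OC)c(Br)c1 | intermediate
5 | 1,3-dibromo-2-methoxy-5-(2-methoxyethenyl)benzene (E/Z mixture, geometry left open) | COC=Cc1cc(Br)c(OC)c(Br)c1 | intermediate
6 | 2-(3,5-dibromo-4-methoxyphenyl)acetaldehyde | O=CCc1cc(Br)c(OC)c(Br)c1 | intermediate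
7 | methyl propiolate | C#CC(=O)OC | starting material
8 | methyl 3-lithiopropiolate (formed in the flask) | [Li]C#CC(=O)OC | intermediate
9 | methyl 5-(3,5-dibromo-4-methoxyphenyl)-4-hydroxypent-2-ynoate (racemic) | COC(=O)C#CC(O)Cc1cc(Br)c(OC)c(Br)c1 | intermediate
10 | methyl (Z)-3,5-bis(3,5-dibromo-4-methoxyphenyl)-4-hydroxypent-2-enoate (racemic, formed in the flask) | COC(=O)/C=C(\C(O)Cc1cc(Br)c(OC)c(Br)c1)c1cc(Br)c(OC)c(Br)c1 | intermediate
11 | 5-(3,5-dibromo-4-methoxybenzyl)-4-(3,5-dibromo-4-methoxyphenyl)furan-2(5H)-one (racemic) | O=C1C=C(c2cc(Br)c(OC)c(Br)c2)C(Cc2cc(Br)c(OC)c(Br)c2)O1 | intermediate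
12 | tert-butyl{[5-(3,5-dibromo-4-methoxybenzyl)-4-(3,5-dibromo-4-methoxyphenyl)furan-2-yl]oxy}dimethylsilane | CC(C)(C)[Si](C)(C)Oc1cc(-c2cc(Br)c(OC)c(Br)c2)c(Cc2cc(Br)c(OC)c(Br)c2)o1 | intermediate
13 | 5-bromo-5-(3,5-dibromo-4-methoxybenzyl)-4-(3,5-dibromo-4-methoxyphenyl)furan-2(5H)-one (racemic, formed in the flask) | O=C1C=C(c2cc(Br)c(OC)c(Br)c2)C(Br)(Cc2cc(Br)c(OC)c(Br)c2)O1 | intermediate
14 | (Z)-5-(3,5-dibromo-4-methoxybenzylidene)-4-(3,5-dibromo-4-methoxyphenyl)furan-2(5H)-one | O=C1C=C(c2cc(Br)c(OC)c(Br)c2)/C(=C/c2cc(Br)c(OC)c(Br)c2)O1 | intermediate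
15 | rubrolide A | O=C1C=C(c2cc(Br)c(O)c(Br)c2)/C(=C/c2cc(Br)c(O)c(Br)c2)O1 | target

Total step count: 9.
Longest linear sequence: 8 steps (3 → 4 → 5 → 6 → 9 → 11 → 12 → 14 → 15). Step 1 is the one-step side branch.

**Steps most likely to fail**

**Step 6.**
- What may go wrong: boron-to-rhodium transfer from the pinacol ester may be slow. Protodeboronation of the rather electron-poor aryl group may then outpace insertion into the hindered internal alkyne, and the propargylic alcohol may drift to the 4-oxo enoate.
- Fallback: the ring is bought and the C5–C6 bond is made by condensation instead. The fallback sets out from 2 and uses 4.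
- A Suzuki–Miyaura coupling of 2 with commercial 4-bromofuran-2(5H)-one (PdCl2(PPh3)2, aq Na2CO3, toluene/EtOH, 40 °C) should give 4-(3,5-dibromo-4-methoxyphenyl)furan-2(5H)-one F1. Zerovalent palladium should insert into the vinylogous acyl bromide far faster than into the ortho-flanked aryl bromides.
- Soft enolisation of F1 (TBSOTf, iPr2NEt, CH2Cl2) should form tert-butyl{[4-(3,5-dibromo-4-methoxyphenyl)furan-2-yl]oxy}dimethylsilane F2.
- F2 adds in the same flask through C5 to aldehyde 4 (vinylogous Mukaiyama aldol). This gives 5-[(tert-butyldimethylsilyloxy)(3,5-dibromo-4-methoxyphenyl)methyl]-4-(3,5-dibromo-4-methoxyphenyl)furan-2(5H)-one F3.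
- DBU then expels silanolate by an E1cB elimination, and the sequence comes back to the route at 14.

**Step 8.**
- What may go wrong: the bromonium source may attack C3 instead of C5, the labile tertiary bromide may hydrolyse before elimination, or control of the alkene geometry may be incomplete.
- Fallback: oxygen replaces bromine as the leaving group. The fallback sets out from 12.
- A Rubottom-type oxidation of 12 with mCPBA (CH2Cl2, 0 °C) should give 5-(3,5-dibromo-4-methoxybenzyl)-4-(3,5-dibromo-4-methoxyphenyl)-5-hydroxyfuran-2(5H)-one F4.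
- Acid-catalysed dehydration (cat. p-TsOH, toluene, reflux with removal of water) runs under equilibrating conditions that favour the Z isomer, and it comes back to the route at 14.

**Step 5.**
- What may go wrong: the thermally fragile lithium propiolate may decompose or add sluggishly, so that enolisation and self-aldol reaction of the arylacetaldehyde take over.
- Fallback: carbon–carbon bond formation is separated from introduction of the ester. The fallback sets out from 6.
- The robust HC≡CMgBr (excess, THF, 0 °C) should give 1-(3,5-dibromo-4-methoxyphenyl)but-3-yn-2-ol F5.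
- Double deprotonation with EtMgBr (2.1 equiv, THF) and carboxylation with CO2 should give 5-(3,5-dibromo-4-methoxyphenyl)-4-hydroxypent-2-ynoic acid F6.
- Alkylation of the carboxylate (MeI, KHCO3, DMF, rt) comes back to the route at 9.

**Further compounds**
F1 | step 6 | 4-(3,5-dibromo-4-methoxyphenyl)furan-2(5H)-one | O=C1C=C(c2cc(Br)c(OC)c(Br)c2)CO1
F2 | step 6 | tert-butyl{[4-(3,5-dibromo-4-methoxyphenyl)furan-2-yl]oxy}dimethylsilane | CC(C)(C)[Si](C)(C)Oc1cc(-c2cc(Br)c(OC)c(Br)c2)co1
F3 | step 6 | 5-[(tert-butyldimethylsilyloxy)(3,5-dibromo-4-methoxyphenyl)methyl]-4-(3,5-dibromo-4-methoxyphenyl)furan-2(5H)-one (racemic mixture of diastereomers) | O=C1C=C(c2cc(Br)c(OC)c(Br)c2)C(O1)C(O[Si](C)(C)C(C)(C)C)c1cc(Br)c(OC)c(Br)c1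
F4 | step 8 | 5-(3,5-dibromo-4-methoxybenzyl)-4-(3,5-dibromo-4-methoxyphenyl)-5-hydroxyfuran-2(5H)-one (racemic) | O=C1C=C(c2cc(Br)c(OC)c(Br)c2)C(O)(Cc2cc(Br)c(OC)c(Br)c2)O1
F5 | step 5 | 1-(3,5-dibromo-4-methoxyphenyl)but-3-yn-2-ol (racemic) | C#CC(O)Cc1cc(Br)c(OC)c(Br)c1
F6 | step 5 | 5-(3,5-dibromo-4-methoxyphenyl)-4-hydroxypent-2-ynoic acid (racemic) | OC(=O)C#CC(O)Cc1cc(Br)c(OC)c(Br)c1
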